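The route rests on cutting the C2–C3 bond of ring A. This exploits the fact that C3 and C19, both attached to the quaternary C4 of ring A, are oxygenated carbons: the cut unravels them into a prochiral methylmalonate on C5, cis on ring B to a two-carbon arm (C1–C2) on C10. In the key step SmI2 converts the electrophilic C2 iodide into an alkylsamarium that attacks one of the two diastereotopic ester carbonyls; one operation closes the cis-fused ring A, creates the C3 ketone and fixes the C4 quaternary stereocentre. The precursor is a ring B enol triflate carrying methyl and 2-iodoethyl at C10 and the malonate at C5.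

Key step: step 8

Remark: labdane numbering is used and α/β refer to the usual drawing with the C10 methyl β; the target as drawn is A/B cis-fused (H-5 β) with 3α-OAc, 4α-Me and 4β-CO2H, and the (R,R)-ligand of step 1 is assumed to give the (S)-malonate as it does with dimethyl malonate.

Step 1
Reactants: 1 (±)-cyclohex-2-en-1-yl acetate; 2 dimethyl methylmalonate
Product: 3 dimethyl 2-[(1S)-cyclohex-2-en-1-yl]-2-methylmalonate
Conditions: [Pd(C3H5)Cl]2 (cat.), (1R,2R)-N,N'-bis[2-(diphenylphosphino)benzoyl]cyclohexane-1,2-diamine (cat.), Cs2CO3, CH2Cl2, rt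
Reagents that add atoms: none
Why: Tsuji–Trost asymmetric allylic alkylation: the racemic acetate ionises to a meso π-allylpalladium complex and the chiral diphosphine steers the malonate anion to one enantiotopic terminus, which sets the future C5 as (S) and consumes both enantiomers of 1.

Step 2
Reactants: 3 dimethyl 2-[(1S)-cyclohex-2-en-1-yl]-2-methylmalonate
Product: 4 dimethyl 2-methyl-2-[(1S)-4-oxocyclohex-2-en-1-yl]malonate
Conditions: Rh2(cap)4 (cat., cap = caprolactamate), t-BuOOH, K2CO3, CH2Cl2, rt
Reagents that add atoms: tert-butyl hydroperoxide CC(C)(C)OO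
Why: Rhodium-catalysed allylic C–H oxidation abstracts hydrogen at the unhindered ring methylene remote from the quaternary malonate and oxygenates that carbon, giving the 4-substituted cyclohex-2-enone without touching the C5 stereocentre.

Step 3
Reactants: 4 dimethyl 2-methyl-2-[(1S)-4-oxocyclohex-2-en-1-yl]malonate
Product: 5 dimethyl 2-[(1S,2R)-2-allyl-4-(trimethylsilyloxy)cyclohex-3-en-1-yl]-2-methylmalonate
Conditions: allylMgBr, CuBr·SMe2, TMSCl, THF, −78 °C; Et3N, pentane work-up
Reagents that add atoms: allylmagnesium bromide C=CC[Mg]Br; chlorotrimethylsilane C[Si](C)(C)Cl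
Why: Copper-mediated conjugate allylation with TMSCl trapping adds the allyl group to C10 anti to the bulky C5 malonate (trans-3,4 product) and delivers the C8/C9 silyl enol ether regiospecifically; the C10 stereocentre made here is erased in step 4.

Step 4
Reactants: 5 dimethyl 2-[(1S,2R)-2-allyl-4-(trimethylsilyloxy)cyclohex-3-en-1-yl]-2-methylmalonate
Product: 6 dimethyl 2-[(1S)-2-allyl-4-oxocyclohex-2-en-1-yl]-2-methylmalonate
Conditions: IBX, 4-methoxypyridine N-oxide, DMSO, rt
Reagents that add atoms: none
Why: IBX-mediated dehydrogenation of a silyl enol ether (a palladium-free Saegusa-type oxidation that cannot engage the allyl alkene) restores the C9=C10 enone regiospecifically, now with the precursor of the two-carbon arm on C10.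

Step 5
Reactants: 6 dimethyl 2-[(1S)-2-allyl-4-oxocyclohex-2-en-1-yl]-2-methylmalonate
Product: 8 dimethyl 2-[(1S,2S)-2-allyl-2-methyl-4-(trifluoromethanesulfonyloxy)cyclohex-3-en-1-yl]-2-methylmalonate, via lithium enolate 7 (not isolated)
Conditions: Me2CuLi (MeLi, CuI), Et2O, −78 → 0 °C; then PhNTf2, THF, 0 °C → rt
Reagents that add atoms: methyllithium [Li]C; N-phenylbis(trifluoromethanesulfonimide) FC(F)(F)S(=O)(=O)N(c1ccccc1)S(=O)(=O)C(F)(F)F
Why: Cuprate conjugate addition to the β,β-disubstituted enone: allylic 1,2-strain with the C10 allyl group holds the C5 malonate pseudoaxial, so methyl enters C10 from the opposite face (methyl trans, allyl cis to the malonate), and the regiodefined enolate is triflated by PhNTf2 to mask the C8 ketone as the C8=C9 enol triflate.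

Step 6
Reactants: 8 dimethyl 2-[(1S,2S)-2-allyl-2-methyl-4-(trifluoromethanesulfonyloxy)cyclohex-3-en-1-yl]-2-methylmalonate
Product: 10 dimethyl 2-[(1S,2S)-2-(2-hydroxyethyl)-2-methyl-4-(trifluoromethanesulfonyloxy)cyclohex-3-en-1-yl]-2-methylmalonate, via aldehyde 9 (not isolated)
Conditions: O3, CH2Cl2/MeOH, −78 °C; then NaBH4, −78 → 0 °C
Reagents that add atoms: ozone O=[O+][O-]
Why: Ozonolysis with reductive work-up: ozone attacks the electron-rich monosubstituted allyl alkene far faster than the electron-poor enol triflate, and NaBH4 reduces the resulting aldehyde in the same flask to the C2 alcohol while the hindered malonate esters are untouched.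

Step 7
Reactants: 10 dimethyl 2-[(1S,2S)-2-(2-hydroxyethyl)-2-methyl-4-(trifluoromethanesulfonyloxy)cyclohex-3-en-1-yl]-2-methylmalonate
Product: 11 dimethyl 2-[(1S,2S)-2-(2-iodoethyl)-2-methyl-4-(trifluoromethanesulfonyloxy)cyclohex-3-en-1-yl]-2-methylmalonate
Conditions: I2, PPh3, imidazole, CH2Cl2, 0 °C → rt
Reagents that add atoms: iodine II
Why: Appel-type iodination converts the unhindered primary alcohol to the primary iodide by SN2 displacement of the oxyphosphonium group.

Step 8
Reactants: 11 dimethyl 2-[(1S,2S)-2-(2-iodoethyl)-2-methyl-4-(trifluoromethanesulfonyloxy)cyclohex-3-en-1-yl]-2-methylmalonate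
Product: 13 methyl 3-oxo-8-(trifluoromethanesulfonyloxy)-11,12,13,14,15,16,17-heptanor-5β-labd-8-en-19-oate (cis-fused; 4β-CO2Me; 4α-Me), via alkylsamarium 12 (not isolated)
Conditions: SmI2 (2.2 equiv), Fe(dbm)3 (cat., dbm = dibenzoylmethanate), THF, −30 °C → rt; cold aq. NH4Cl
Reagents that add atoms: none
Why: SmI2 (with catalytic Fe(dbm)3) reduces the primary C2–I bond by two single-electron transfers to a primary alkylsamarium, which adds to one ester carbonyl of the C4 methylmalonate and expels methoxide, so that two carbons that are both electrophilic in 11 are joined by polarity reversal at C2. The closest known reaction type is the samarium Barbier-type intramolecular nucleophilic acyl substitution of ω-iodo esters to cyclic ketones. Ring A closes by 6-exo-trig attack on the carbonyl through a chair-like transition state, and the cis fusion is inherited from the cis relation of the C10 ethyl arm and the C5 malonate on ring B. The only new stereocentre, C4, is set by the choice between the two diastereotopic esters: the ester anti to H-5 is the one within reach of C2, and of the two rotamers that offer an ester there the one that keeps the C4 methyl equatorial and puts the surviving ester axial, syn to the C10 methyl, avoids a methyl/methyl syn-pentane clash, which gives 4α-Me/4β-CO2Me. The step needs this group selectivity and must stop at the ketone; the hindered ketone, the use of only two equivalents of SmI2 and the inertness of the enol triflate and the esters to SmI2 should secure it.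

Step 9
Reactants: 13 methyl 3-oxo-8-(trifluoromethanesulfonyloxy)-11,12,13,14,15,16,17-heptanor-5β-labd-8-en-19-oate
Product: 15 methyl 3α-acetoxy-8-(trifluoromethanesulfonyloxy)-11,12,13,14,15,16,17-heptanor-5β-labd-8-en-19-oate, via lithium alkoxide 14 (not isolated)
Conditions: LiBH(s-Bu)3, THF, −78 °C; then Ac2O, DMAP, −78 °C → rt
Reagents that add atoms: acetic anhydride CC(=O)OC(C)=O
Why: Substrate-controlled hydride reduction followed by in situ acylation: the bulky borohydride attacks C3 from the convex β face of the cis-decalin (the α face is screened by the syn-axial C6 methylene of ring B), giving the 3α-alkoxide, that is (3R), which Ac2O/DMAP acetylates before work-up.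

Step 10
Reactants: 15 methyl 3α-acetoxy-8-(trifluoromethanesulfonyloxy)-11,12,13,14,15,16,17-heptanor-5β-labd-8-en-19-oate
Product: 16 methyl 3α-acetoxy-17-hydroxy-11,12,13,14,15,16-hexanor-5β-labd-8-en-19-oate
Conditions: Bu3SnCH2OH, Pd(PPh3)4 (cat.), LiCl, 1,4-dioxane, 100 °C
Reagents that add atoms: (tributylstannyl)methanol OC[Sn](CCCC)(CCCC)CCCC
Why: Stille coupling of the enol triflate with (tributylstannyl)methanol (LiCl-assisted transmetalation) installs C17 as a primary allylic alcohol on C8 with the C8=C9 alkene retained.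

Step 11
Reactants: 16 methyl 3α-acetoxy-17-hydroxy-11,12,13,14,15,16-hexanor-5β-labd-8-en-19-oate
Product: 18 methyl 3α-acetoxy-12-oxo-13,14,15,16-tetranor-5β-labd-8(17)-en-19-oate, via allyl vinyl ether 17 (not isolated)
Conditions: ethyl vinyl ether, Hg(OAc)2 (cat.), reflux; then xylene, 140 °C
Reagents that add atoms: ethyl vinyl ether C=COCC
Why: Transvinylation to the allyl vinyl ether and Claisen [3,3] rearrangement through a chair transition state form the C9–C11 bond and move the alkene to the exocyclic C8=C17 position; the new bond forms at C9 on the convex β face, anti to the pseudoaxial C1 of ring A on C10, which sets C9 with the side chain β (H-9 α).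

Step 12
Reactants: 18 methyl 3α-acetoxy-12-oxo-13,14,15,16-tetranor-5β-labd-8(17)-en-19-oate
Product: 19 methyl 3α-acetoxy-12-hydroxy-13,14,15,16-tetranor-5β-labd-8(17)-en-19-oate
Conditions: NaBH4, MeOH, 0 °C
Reagents that add atoms: none
Why: Chemoselective borohydride reduction of the aldehyde; the acetate and the hindered methyl ester are not reduced at 0 °C.

Step 13
Reactants: 19 methyl 3α-acetoxy-12-hydroxy-13,14,15,16-tetranor-5β-labd-8(17)-en-19-oate
Product: 20 methyl 3α-acetoxy-12-iodo-13,14,15,16-tetranor-5β-labd-8(17)-en-19-oate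
Conditions: I2, PPh3, imidazole, CH2Cl2, 0 °C → rt
Reagents that add atoms: iodine II
Why: Appel-type iodination of the primary alcohol by SN2 displacement, as in step 7.

Step 14
Reactants: 20 methyl 3α-acetoxy-12-iodo-13,14,15,16-tetranor-5β-labd-8(17)-en-19-oate
Product: 21 methyl 3α-acetoxy-5β-labda-8(17),13(16),14-trien-19-oate
Conditions: buta-1,3-dien-2-ylmagnesium chloride (THF solution from chloroprene and Mg), Li2CuCl4 (cat.), THF/NMP, −20 → 0 °C
Reagents that add atoms: buta-1,3-dien-2-ylmagnesium chloride C=CC(=C)[Mg]Cl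
Why: Copper-catalysed sp3–sp2 cross-coupling of a primary alkyl iodide with an alkenyl Grignard reagent (Kochi-type alkylation), which at low temperature outpaces addition to the acetate and the hindered ester and installs the 2-substituted buta-1,3-diene (C13–C16) in one step.

Step 15
Reactants: 21 methyl 3α-acetoxy-5β-labda-8(17),13(16),14-trien-19-oate
Product: 22 3α-acetoxy-5β-labda-8(17),13(16),14-trien-19-oic acid (target)
Conditions: LiI, pyridine, reflux; then cold dilute HCl
Reagents that add atoms: none
Why: SN2 demethylation by iodide at the O–CH3 carbon is insensitive to the steric hindrance of the C4 carboxyl and leaves the secondary acetate (no unhindered O-alkyl carbon), the diene and the exocyclic alkene untouched, and acidification liberates the acid.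

Compound list
1 | (±)-cyclohex-2-en-1-yl acetate | CC(=O)OC1C=CCCC1 | starting material
2 | dimethyl methylmalonate | COC(=O)C(C)C(=O)OC | starting material
3 | dimethyl 2-[(1S)-cyclohex-2-en-1-yl]-2-methylmalonate | C1=C[C@@H](C(C)(C(=O)OC)C(=O)OC)CCC1 | intermediate
4 | dimethyl 2-methyl-2-[(1S)-4-oxocyclohex-2-en-1-yl]malonate | O=C1C=C[C@@H](C(C)(C(=O)OC)C(=O)OC)CC1 | intermediate
5 | dimethyl 2-[(1S,2R)-2-allyl-4-(trimethylsilyloxy)cyclohex-3-en-1-yl]-2-methylmalonate (allyl trans to the malonate) | C[Si](C)(C)OC1=C[C@H](CC=C)[C@@H](C(C)(C(=O)OC)C(=O)OC)CC1 | intermediate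
6 | dimethyl 2-[(1S)-2-allyl-4-oxocyclohex-2-en-1-yl]-2-methylmalonate | O=C1C=C(CC=C)[C@@H](C(C)(C(=O)OC)C(=O)OC)CC1 | intermediate
7 | lithium enolate (C8–OLi, C8=C9) formed by methyl addition to 6, not isolated | C1=C(O[Li])CC[C@H](C(C)(C(=O)OC)C(=O)OC)[C@]1(C)CC=C | intermediate
8 | dimethyl 2-[(1S,2S)-2-allyl-2-methyl-4-(trifluoromethanesulfonyloxy)cyclohex-3-en-1-yl]-2-methylmalonate (C10 methyl trans, allyl cis to the malonate) | C1=C(OS(=O)(=O)C(F)(F)F)CC[C@H](C(C)(C(=O)OC)C(=O)OC)[C@]1(C)CC=C | intermediate
9 | dimethyl 2-methyl-2-[(1S,2S)-2-methyl-2-(2-oxoethyl)-4-(trifluoromethanesulfonyloxy)cyclohex-3-en-1-yl]malonate, not isolated | C1=C(OS(=O)(=O)C(F)(F)F)CC[C@H](C(C)(C(=O)OC)C(=O)OC)[C@]1(C)CC=O | intermediate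
10 | dimethyl 2-[(1S,2S)-2-(2-hydroxyethyl)-2-methyl-4-(trifluoromethanesulfonyloxy)cyclohex-3-en-1-yl]-2-methylmalonate | C1=C(OS(=O)(=O)C(F)(F)F)CC[C@H](C(C)(C(=O)OC)C(=O)OC)[C@]1(C)CCO | intermediate
11 | dimethyl 2-[(1S,2S)-2-(2-iodoethyl)-2-methyl-4-(trifluoromethanesulfonyloxy)cyclohex-3-en-1-yl]-2-methylmalonate | C1=C(OS(=O)(=O)C(F)(F)F)CC[C@H](C(C)(C(=O)OC)C(=O)OC)[C@]1(C)CCI | intermediate
12 | alkylsamarium diiodide at C2 formed from 11, not isolated | C1=C(OS(=O)(=O)C(F)(F)F)CC[C@H](C(C)(C(=O)OC)C(=O)OC)[C@]1(C)CC[Sm](I)I | intermediate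
13 | methyl 3-oxo-8-(trifluoromethanesulfonyloxy)-11,12,13,14,15,16,17-heptanor-5β-labd-8-en-19-oate (cis-fused; 10β-Me, 5β-H, 4β-CO2Me, 4α-Me) | C1=C(OS(=O)(=O)C(F)(F)F)CC[C@H]2[C@]1(C)CCC(=O)[C@]2(C)C(=O)OC | intermediate
14 | lithium 3α-alkoxide formed by reduction of 13, not isolated | C1=C(OS(=O)(=O)C(F)(F)F)CC[C@H]2[C@]1(C)CC[C@@H](O[Li])[C@]2(C)C(=O)OC | intermediate
15 | methyl 3α-acetoxy-8-(trifluoromethanesulfonyloxy)-11,12,13,14,15,16,17-heptanor-5β-labd-8-en-19-oate | C1=C(OS(=O)(=O)C(F)(F)F)CC[C@H]2[C@]1(C)CC[C@@H](OC(C)=O)[C@]2(C)C(=O)OC | intermediate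
16 | methyl 3α-acetoxy-17-hydroxy-11,12,13,14,15,16-hexanor-5β-labd-8-en-19-oate | C1=C(CO)CC[C@H]2[C@]1(C)CC[C@@H](OC(C)=O)[C@]2(C)C(=O)OC | intermediate
17 | 17-O-vinyl ether of 16, not isolated | C1=C(COC=C)CC[C@H]2[C@]1(C)CC[C@@H](OC(C)=O)[C@]2(C)C(=O)OC | intermediate
18 | methyl 3α-acetoxy-12-oxo-13,14,15,16-tetranor-5β-labd-8(17)-en-19-oate (9β side chain) | O=CC[C@H]1C(=C)CC[C@H]2[C@]1(C)CC[C@@H](OC(C)=O)[C@]2(C)C(=O)OC | intermediate
19 | methyl 3α-acetoxy-12-hydroxy-13,14,15,16-tetranor-5β-labd-8(17)-en-19-oate | OCC[C@H]1C(=C)CC[C@H]2[C@]1(C)CC[C@@H](OC(C)=O)[C@]2(C)C(=O)OC | intermediate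
20 | methyl 3α-acetoxy-12-iodo-13,14,15,16-tetranor-5β-labd-8(17)-en-19-oate | ICC[C@H]1C(=C)CC[C@H]2[C@]1(C)CC[C@@H](OC(C)=O)[C@]2(C)C(=O)OC | intermediate
21 | methyl 3α-acetoxy-5β-labda-8(17),13(16),14-trien-19-oate | C=CC(=C)CC[C@H]1C(=C)CC[C@H]2[C@]1(C)CC[C@@H](OC(C)=O)[C@]2(C)C(=O)OC | intermediate
22 | 3α-acetoxy-5β-labda-8(17),13(16),14-trien-19-oic acid | C=CC(=C)CC[C@H]1C(=C)CC[C@H]2[C@]1(C)CC[C@@H](OC(C)=O)[C@]2(C)C(=O)O | target

Total step count: 15. Longest linear sequence: 15 steps (1 or 2 to 22).

Steps most likely to fail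

Step 8. The alkylsamarium may be quenched by protonation before it reaches the hindered ester, or it may discriminate poorly between the two diastereotopic esters. The fallback sets out from iodide 11: displacement with PhSO2Na (DMF, 60 °C) gives the 2-(phenylsulfonyl)ethyl malonate F1. LiHMDS (THF, −78 → 0 °C) then forms the α-sulfonyl carbanion, which closes ring A by a Dieckmann-type acylation to the cyclic β-keto sulfone F2. This stabilised, bulkier nucleophile reacts through a later, more product-like transition state and the product is drained as its enolate. Reductive desulfonylation with Al/Hg amalgam in aqueous THF returns the route to keto ester 13.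

Step 5. Conjugate addition may stall at the congested C10, or the cuprate may deprotonate the doubly allylic C1 methylene. The fallback sets out from enone 6: Corey–Chaykovsky cyclopropanation with dimethylsulfoxonium methylide (Me3S(O)I, NaH, DMSO), anti to the malonate, gives the cyclopropyl ketone F3. SmI2/HMPA in THF opens the derived ketyl by cleavage of the exocyclic cyclopropane bond, which turns the bridging CH2 into the C10 methyl and leaves the C8/C9 samarium enolate. PhNTf2 added to the same flask triflates this enolate and rejoins the route at 8.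

Step 9. Facial selectivity of hydride delivery may be poor, because two chair forms of ring A present opposite faces of C3 to a bulky hydride. The fallback sets out from ketone 13 and uses reagent control: Corey–Bakshi–Shibata reduction with (S)-2-methyl-CBS-oxazaborolidine and catecholborane (toluene, −40 °C) differentiates the quaternary C4 flank from the C2 methylene flank and should give the 3α-alcohol F4, that is (3R), irrespective of ring conformation. Ac2O, DMAP and pyridine then give 15.

Further compounds
F1 | step 8 | dimethyl 2-methyl-2-[(1S,2S)-2-methyl-2-(2-(phenylsulfonyl)ethyl)-4-(trifluoromethanesulfonyloxy)cyclohex-3-en-1-yl]malonate | C1=C(OS(=O)(=O)C(F)(F)F)CC[C@H](C(C)(C(=O)OC)C(=O)OC)[C@]1(C)CCS(=O)(=O)c3ccccc3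
F2 | step 8 | methyl 3-oxo-2-(phenylsulfonyl)-8-(trifluoromethanesulfonyloxy)-11,12,13,14,15,16,17-heptanor-5β-labd-8-en-19-oate (C2 epimers) | C1=C(OS(=O)(=O)C(F)(F)F)CC[C@H]2[C@]1(C)CC(S(=O)(=O)c3ccccc3)C(=O)[C@]2(C)C(=O)OC
F3 | step 5 | dimethyl 2-methyl-2-(6-allyl-2-oxobicyclo[4.1.0]heptan-5-yl)malonate (cyclopropane CH2 on the β face, anti to the malonate) | O=C1CC[C@H](C(C)(C(=O)OC)C(=O)OC)[C@@]2(CC=C)C[C@@H]12
F4 | step 9 | methyl 3α-hydroxy-8-(trifluoromethanesulfonyloxy)-11,12,13,14,15,16,17-heptanor-5β-labd-8-en-19-oate | C1=C(OS(=O)(=O)C(F)(F)F)CC[C@H]2[C@]1(C)CC[C@@H](O)[C@]2(C)C(=O)OC
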